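**Retrosynthetic overview**
1. The target is two (+)-catechin units joined by one biaryl bond, C6' of ring B of the upper unit to C6 of ring A of the lower unit. All four stereocentres (2R,3S in each unit) are those of (+)-catechin.
2. Key disconnection: the C6'–C6 biaryl bond, made by anodic dehydrogenative head-to-tail coupling of two molecules of one monomer.
3. Monomer: 8-bromo-5,7,3',4'-tetra-O-benzyl-(+)-catechin, from (+)-catechin by benzylation and C8 bromination. The bromine blocks C8 and steers oxidation to ring B.
4. One final hydrogenolysis removes eight benzyl groups and both bromines.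
5. Ring order: no ring is built; rings A, B and C of both units come intact from (+)-catechin.

Assumption: the target SMILES defines no biaryl axis, so the C6'–C6 axis is treated as freely equilibrating rotamers (they may show as doubled or broad NMR signals); "upper unit" is the unit linked through ring B, "lower unit" the unit linked through ring A.

**Step 1**
Reactants: 1 (+)-catechin; 2 benzyl bromide
Product: 3 5,7,3',4'-tetra-O-benzyl-(+)-catechin
Conditions: BnBr (4.4 equiv), K2CO3 (4.5 equiv), DMF, −10 °C → rt, Ar, 48 h
Reagents that add atoms: benzyl bromide, BrCc1ccccc1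
Why: Williamson ether synthesis; carbonate deprotonates only the four phenols, not the secondary 3-OH, and C2 and C3 are not touched, so the (2R,3S) configuration is carried through (expected about 70%).

**Step 2**
Reactants: 3 5,7,3',4'-tetra-O-benzyl-(+)-catechin; 4 N-bromosuccinimide
Product: 5 8-bromo-5,7,3',4'-tetra-O-benzyl-(+)-catechin
Conditions: NBS (1.0 equiv), CH2Cl2, −78 °C → rt
Reagents that add atoms: N-bromosuccinimide, O=C1CCC(=O)N1Br
Why: Electrophilic aromatic bromination; the trioxygenated ring A reacts far faster than ring B, and in 5,7-di-O-alkyl flavans C8 is attacked selectively over C6 (well precedented, above 90%); no stereocentre is involved.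

**Step 3**
Reactants: 5 8-bromo-5,7,3',4'-tetra-O-benzyl-(+)-catechin (two molecules)
Product: 6 head-to-tail dimer: 8-bromo-5,7,3',4'-tetra-O-benzyl-(+)-catechin whose ring B carbon C6' is bonded to C6 of a second 8-bromo-5,7,3',4'-tetra-O-benzyl-(+)-catechin (2R,3S in both units)
Conditions: boron-doped diamond anode, Pt cathode, undivided cell, constant current 3 mA cm−2, 0.45 F mol−1, Bu4NPF6 (0.1 M), HFIP/CH2Cl2 4:1, 0.15 M in 5, 15 °C; stop at about 45% conversion, recover and recycle 5
Reagents that add atoms: none
Why: Proposed new method: anodic dehydrogenative ring B to ring A homocoupling of a flavan polyether — ring B (a 4-alkyl-1,2-dibenzyloxybenzene) has the lowest oxidation potential (estimated 0.2 V below the brominated ring A) and gives a radical cation that HFIP keeps long-lived and non-basic; its electrophilic site is C6', para to the 3'-oxygen, the same site at which 3,4-dimethoxytoluene dimerises; the best nucleophile present is ring A of a second molecule of 5, a 1,3,5-trioxygenated arene far more nucleophilic than the veratrole-type ring B, and its only free position is C6 because C8 carries bromine; C–C bond formation, a second electron transfer and loss of a proton give the biaryl while H2 forms at the cathode; bromine therefore blocks C8, keeps ring A from being oxidised (avoiding the C4 benzylic oxidation typical of flavan ring A), and is removed in the last step; no stereocentre is formed or touched; the closest known reaction type is anodic dehydrogenative arene–arene cross-coupling in fluorinated alcohols and the non-phenolic oxidative biaryl coupling of veratroles with 1,3,5-trialkoxybenzenes (expected 25–30% isolated, 55–60% based on recovered 5).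

**Step 4**
Reactants: 6 the octa-O-benzyl dibromo dimer
Product: 7 the target
Conditions: H2 (1 atm), Pd(OH)2/C (20 wt%), Et3N (2.5 equiv), THF/MeOH/H2O 20:1:1, rt, 8 h; filter, AcOH, Sephadex LH-20, lyophilise
Reagents that add atoms: none
Why: Palladium-catalysed hydrogenolysis cleaves the eight aryl benzyl ethers and, with Et3N scavenging HBr, both aryl C–Br bonds in one operation, as in standard deprotection of brominated procyanidin benzyl ethers; the cyclic C2–O bond and the four stereocentres are not affected.

**Compound list**
1 | (+)-catechin, (2R,3S)-2-(3,4-dihydroxyphenyl)chroman-3,5,7-triol | Oc1cc(O)c2c(c1)O[C@H](c1ccc(O)c(O)c1)[C@@H](O)C2 | starting material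
2 | benzyl bromide | BrCc1ccccc1 | starting material
3 | 5,7,3',4'-tetra-O-benzyl-(+)-catechin, (2R,3S), free 3-OH | C(c1ccccc1)Oc1cc(OCc2ccccc2)c2c(c1)O[C@H](c1ccc(OCc3ccccc3)c(OCc3ccccc3)c1)[C@@H](O)C2 | intermediate
4 | N-bromosuccinimide | O=C1CCC(=O)N1Br | starting material
5 | 8-bromo-5,7,3',4'-tetra-O-benzyl-(+)-catechin, (2R,3S) | C(c1ccccc1)Oc1cc(OCc2ccccc2)c2c(c1Br)O[C@H](c1ccc(OCc3ccccc3)c(OCc3ccccc3)c1)[C@@H](O)C2 | intermediate
6 | octa-O-benzyl-8,8-dibromo dimer: C6' (ring B) of one unit of 5 bonded to C6 (ring A) of a second unit of 5; (2R,3S) in both units, both 3-OH free | C(c1ccccc1)Oc1cc(OCc2ccccc2)c2c(c1Br)O[C@H](c1cc(OCc3ccccc3)c(OCc3ccccc3)cc1-c1c(OCc3ccccc3)c(Br)c3c(c1OCc1ccccc1)C[C@H](O)[C@@H](c1ccc(OCc4ccccc4)c(OCc4ccccc4)c1)O3)[C@@H](O)C2 | intermediate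
7 | target: a biaryl dehydrodicatechin; (2R,3S) in both units | Oc1cc(O)c2c(c1)O[C@H](c1cc(O)c(O)cc1-c1c(O)cc3c(c1O)C[C@H](O)[C@@H](c1ccc(O)c(O)c1)O3)[C@@H](O)C2 | target

**Step count and risks**
Total steps: 4. Longest linear sequence: 4 (the coupling joins two molecules of the same intermediate).

Most likely to fail, in order:

Step 3, the proposed new anodic coupling. The risks are:
- competing ring B/ring B (6'–6') coupling;
- loss of the C2 benzylic proton from the radical cation;
- anodic debenzylation;
- chain growth beyond the dimer, since 6 still carries a free C6–H and an oxidisable ring B (hence the charge limit).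

The fallback uses known chemistry and gives up protection and regiocontrol. It sets out from 1: (+)-catechin itself is oxidised with a polyphenol oxidase (or laccase) and air in acetate buffer at pH 3.5–4, room temperature, to partial conversion. The ring B o-quinone is then attacked by ring A of a second catechin, which is the known route to the colourless dehydrodicatechins: the 6'→8 biaryl as the main product, the 6'→6 biaryl, and diaryl ethers. The mixture is quenched with ascorbic acid and 7 is isolated by preparative reversed-phase HPLC, so the fallback comes back to the route at 7 in low yield. New compounds on the way: none F0.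

Step 4, the tenfold hydrogenolysis. The risks are incomplete removal of the hindered C8 bromines, catalyst poisoning by bromide, and base-induced C2 epimerisation or air oxidation of the free polyphenol in the presence of Et3N. The fallback separates the two tasks and sets out from 6. Bromine–lithium exchange (n-BuLi, 6 equiv, THF, −78 °C; two equivalents are used by the 3-OH groups) followed by a methanol quench gives the bromine-free octa-O-benzyl dimer F1. Base-free hydrogenolysis (H2, Pd(OH)2/C, THF/MeOH/H2O, rt) then returns to the route at 7.

Step 1, the fourfold benzylation. The risks are C-benzylation at C6/C8, partial 3-O-benzylation, and oxidation or C2 epimerisation of the free phenoxides. The fallback avoids a high concentration of free phenoxide and sets out from 1. Ac2O/pyridine gives (+)-catechin pentaacetate F2. Acetate-to-benzyl exchange (BnBr, K2CO3, MeOH 6 equiv, DMF, rt) releases and benzylates the phenoxides one at a time and leaves the slower-cleaving secondary ester, giving 3-O-acetyl-5,7,3',4'-tetra-O-benzyl-(+)-catechin F3. K2CO3 in MeOH/THF removes the 3-acetate and returns to the route at 3.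

**Further compounds**
F0 | step 3 | none | none
F1 | step 4 | bromine-free octa-O-benzyl dimer, (2R,3S) in both units | C(c1ccccc1)Oc1cc(OCc2ccccc2)c2c(c1)O[C@H](c1cc(OCc3ccccc3)c(OCc3ccccc3)cc1-c1c(OCc3ccccc3)cc3c(c1OCc1ccccc1)C[C@H](O)[C@@H](c1ccc(OCc4ccccc4)c(OCc4ccccc4)c1)O3)[C@@H](O)C2
F2 | step 1 | (+)-catechin pentaacetate, (2R,3S) | CC(=O)Oc1cc(OC(C)=O)c2c(c1)O[C@H](c1ccc(OC(C)=O)c(OC(C)=O)c1)[C@@H](OC(C)=O)C2
F3 | step 1 | 3-O-acetyl-5,7,3',4'-tetra-O-benzyl-(+)-catechin, (2R,3S) | C(c1ccccc1)Oc1cc(OCc2ccccc2)c2c(c1)O[C@H](c1ccc(OCc3ccccc3)c(OCc3ccccc3)c1)[C@@H](OC(C)=O)C2
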